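**Retrosynthetic overview**
- Target ⇐ opening of a temporary enol lactone and butenyl→prenyl cross-metathesis ⇐ dearomative Claisen shift of an O5 but-3-en-2-yl ether onto C6, which sets the quaternary carbon by 1,3-chirality transfer from (S)-but-3-en-2-ol.
- C6–CH2 bond: Negishi coupling of the aromatic 6-iodo tricycle with the C11 alkylzinc; its stereocentre comes from methyl (R)-glycidate (epoxide opening, then invertive alkenylcuprate displacement of the α-triflate).
- C8–CH(Ph) bond and lactone ring: invertive Friedel–Crafts opening of (R)-4-phenyloxetan-2-one, made from (R)-3-hydroxy-3-phenylpropanoic acid.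
- cis-Chromanone: photo-Fries acyl shift of the phloroglucinol ester of (2S,3S)-3-hydroxy-2-methylbutanoic acid (from ethyl (S)-3-hydroxybutanoate), then invertive Mitsunobu ring closure.
- Ring order: benzene ring bought (phloroglucinol) → chromanone ring → lactone ring (temporary) → carbocycle dearomatised last; lactone opened at the end.

Assumption: the target is an enolised β-triketone whose tautomers interconvert; the given SMILES is taken as one drawing of that single compound.

**Route**

Step 1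
Reactants: 1 ethyl (3S)-3-hydroxybutanoate
Product: 3 (2S,3S)-3-hydroxy-2-methylbutanoic acid, via ethyl ester 2 (not isolated)
Conditions: LiN(iPr)2 (2.2 equiv, commercial), THF, −78 → −20 °C; MeI, DMPU, −78 → 0 °C; then LiOH, THF/H2O, 25 °C; aq. HCl work-up
Reagents that add atoms: iodomethane (CI); lithium hydroxide ([Li+].[OH-])
Why: Fráter–Seebach alkylation, in which the chelated alkoxide–enolate is methylated anti to the bought C3 centre (about 95:5) to set C2 as S, followed by saponification.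

Step 2
Reactants: 3 (2S,3S)-3-hydroxy-2-methylbutanoic acid; 4 phloroglucinol (benzene-1,3,5-triol)
Product: 5 3,5-dihydroxyphenyl (2S,3S)-3-hydroxy-2-methylbutanoate
Conditions: EDC·HCl, DMAP (10 mol%), 4 (4 equiv), THF, 0 → 25 °C
Reagents that add atoms: none
Why: Carbodiimide (Steglich-type) esterification; the excess of the threefold-symmetric triol gives the mono-ester and the phenol outcompetes the hindered secondary alcohol.

Step 3
Reactants: 5 3,5-dihydroxyphenyl (2S,3S)-3-hydroxy-2-methylbutanoate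
Product: 6 (2S,3S)-3-hydroxy-2-methyl-1-(2,4,6-trihydroxyphenyl)butan-1-one
Conditions: hν (254 nm, low-pressure Hg lamp, quartz), degassed MeCN, 25 °C
Reagents that add atoms: none
Why: Photo-Fries rearrangement: O–acyl homolysis and in-cage recombination form the aryl–acyl bond, ortho and para recombination give the same ketone because all ring carbons are equivalent, and the acyl radical keeps its α-stereocentre.

Step 4
Reactants: 6 (2S,3S)-3-hydroxy-2-methyl-1-(2,4,6-trihydroxyphenyl)butan-1-one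
Product: 7 (2R,3S)-5,7-dihydroxy-2,3-dimethylchroman-4-one (cis)
Conditions: PPh3, DIAD, THF (0.01 M), 0 °C
Reagents that add atoms: none
Why: Intramolecular Mitsunobu etherification by either of the two equivalent ortho-phenols with inversion at the carbinol carbon, so the anti (2S,3S) ketol gives the cis (2R,3S) chromanone.

Step 5
Reactants: 7 (2R,3S)-5,7-dihydroxy-2,3-dimethylchroman-4-one
Product: 8 (2R,3S)-5-hydroxy-2,3-dimethyl-7-[tri(propan-2-yl)silyloxy]chroman-4-one
Conditions: iPr3SiCl, imidazole, DMF, 0 °C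
Reagents that add atoms: chlorotri(propan-2-yl)silane (CC(C)[Si](Cl)(C(C)C)C(C)C)
Why: Selective silylation of the free, more acidic 7-OH; the 5-OH is held in a hydrogen bond to the ketone and does not react.

Step 6
Reactants: 8 (2R,3S)-5-hydroxy-2,3-dimethyl-7-[tri(propan-2-yl)silyloxy]chroman-4-one
Product: 10 (2R,3S)-5,7-dihydroxy-6-iodo-2,3-dimethylchroman-4-one, via silylated iodide 9 (not isolated)
Conditions: BnMe3N+ ICl2− (1.05 equiv), CaCO3, CH2Cl2/MeOH, 25 °C; then Bu4NF, AcOH, THF, 0 °C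
Reagents that add atoms: benzyltrimethylammonium dichloroiodate (C[N+](C)(C)Cc1ccccc1.Cl[I-]Cl)
Why: Electrophilic aromatic iodination ortho to the chelated 5-hydroxyl (the pattern reported for 5-hydroxy-7-alkoxychromones with this reagent) puts iodine on C6, then buffered fluoride desilylation frees the 7-OH.

Step 7
Reactants: 11 (3R)-3-hydroxy-3-phenylpropanoic acid
Product: 12 (4R)-4-phenyloxetan-2-one
Conditions: PhSO2Cl, pyridine, 0 °C
Reagents that add atoms: none
Why: β-Lactonisation by carboxyl activation (Adam procedure); the carbinol C–O bond is not broken, so configuration is retained.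

Step 8
Reactants: 10 (2R,3S)-5,7-dihydroxy-6-iodo-2,3-dimethylchroman-4-one; 12 (4R)-4-phenyloxetan-2-one
Product: 14 (2R,3S,10S)-5-hydroxy-6-iodo-2,3-dimethyl-10-phenyl-2,3,9,10-tetrahydropyrano[2,3-f]chromene-4,8-dione, via seco acid 13 (not isolated)
Conditions: (CF3)2CHOH, 0 → 25 °C; then EDC·HCl, CH2Cl2, 25 °C
Reagents that add atoms: none
Why: Proposed new method: stereoinvertive Friedel–Crafts ring-opening of an enantiopure β-aryl-β-lactone by the only free ring carbon (C8, activated by O1, O7 and the para 5-OH) in hexafluoroisopropanol, where hydrogen-bond activation and strain release allow SN2-type attack at the benzylic C–O bond with inversion ((4R)-12 gives 10S) and free the acid, which the carbodiimide closes onto the neighbouring 7-OH; the closest known reaction types are the invertive Friedel–Crafts opening of enantioenriched styrene oxides and 2-aryl-N-sulfonylaziridines by electron-rich arenes and Friedel–Crafts alkylation with β-propiolactone by alkyl–oxygen cleavage.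

Step 9
Reactants: 15 methyl (2R)-oxirane-2-carboxylate (methyl (R)-glycidate)
Product: 16 methyl (2R)-2-hydroxy-5-methylhex-5-enoate
Conditions: CH2=C(CH3)CH2MgCl (1.3 equiv), CuBr·SMe2 (10 mol%), THF, −78 → −40 °C
Reagents that add atoms: 2-methylallylmagnesium chloride (CC(=C)C[Mg]Cl)
Why: Copper-catalysed Grignard opening of the epoxide at its unsubstituted carbon; the bought stereocentre is not touched.

Step 10
Reactants: 16 methyl (2R)-2-hydroxy-5-methylhex-5-enoate
Product: 18 methyl (2R)-5-methyl-2-(2-methylprop-1-en-1-yl)hex-5-enoate, via triflate 17 (not isolated)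
Conditions: Tf2O, 2,6-lutidine, CH2Cl2, −78 °C; then (Me2C=CH)2CuMgBr [from Me2C=CHMgBr (2 equiv) and CuBr·SMe2 (1 equiv)], THF, −78 → −30 °C
Reagents that add atoms: 2-methylprop-1-enylmagnesium bromide (CC(C)=C[Mg]Br)
Why: SN2 displacement of an α-triflyloxy ester by an alkenylcuprate with clean inversion, which sets the side-chain stereocentre from the glycidate carbon.

Step 11
Reactants: 18 methyl (2R)-5-methyl-2-(2-methylprop-1-en-1-yl)hex-5-enoate
Product: 19 (2R)-5-methyl-2-(2-methylprop-1-en-1-yl)hex-5-en-1-ol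
Conditions: iBu2AlH (2.2 equiv), CH2Cl2, −78 → 0 °C
Reagents that add atoms: none
Why: Hydride reduction of the ester under non-basic, cold conditions, so the α-stereocentre and the β,γ-alkene stay in place.

Step 12
Reactants: 19 (2R)-5-methyl-2-(2-methylprop-1-en-1-yl)hex-5-en-1-ol
Product: 20 (2R)-1-iodo-5-methyl-2-(2-methylprop-1-en-1-yl)hex-5-ene
Conditions: I2, PPh3, imidazole, CH2Cl2, 0 °C
Reagents that add atoms: iodine (II)
Why: Appel-type iodination of a primary alcohol; the stereocentre is one carbon away and untouched.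

Step 13
Reactants: 20 (2R)-1-iodo-5-methyl-2-(2-methylprop-1-en-1-yl)hex-5-ene; 14 (2R,3S,10S)-5-hydroxy-6-iodo-2,3-dimethyl-10-phenyl-2,3,9,10-tetrahydropyrano[2,3-f]chromene-4,8-dione
Product: 22 (2R,3S,10S)-5-hydroxy-2,3-dimethyl-6-[(2S)-5-methyl-2-(2-methylprop-1-en-1-yl)hex-5-en-1-yl]-10-phenyl-2,3,9,10-tetrahydropyrano[2,3-f]chromene-4,8-dione, via alkylzinc iodide 21 (not isolated)
Conditions: Zn dust, LiCl, THF, 40 °C; then 14, Pd(OAc)2 (3 mol%), SPhos (6 mol%), THF, 40 °C
Reagents that add atoms: none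
Why: Negishi sp3–sp2 coupling; the polar organozinc avoids the vinyl-shift and cyclisation pathways open to the corresponding radical, tolerates the lactone and the chelated phenol, and leaves the β-stereocentre alone.

Step 14
Reactants: 22 (see step 13); 23 (2S)-but-3-en-2-ol
Product: 25 (2R,3S,6R,10S)-6-[(2E)-but-2-en-1-yl]-2,3-dimethyl-6-[(2S)-5-methyl-2-(2-methylprop-1-en-1-yl)hex-5-en-1-yl]-10-phenyl-2,3,9,10-tetrahydropyrano[2,3-f]chromene-4,5,8(6H)-trione, via butenyl aryl ether 24 (not isolated)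
Conditions: PBu3, ADDP, PhMe, 0 → 25 °C; then 130 °C, sealed tube
Reagents that add atoms: none
Why: Mitsunobu etherification of the only free phenol inverts 23 to the (R)-ether, whose chair-like aromatic Claisen rearrangement (methyl equatorial, E-alkene) can only end productively on C6 and delivers the butenyl group to one face, setting the quaternary carbon by 1,3-chirality transfer (expected about 10:1).

Step 15
Reactants: 25 (see step 14)
Product: 27 CNP0155375.1 (target), via prenyl lactone 26 (not isolated)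
Conditions: second-generation Grubbs catalyst RuCl2(=CHPh)(PCy3)(H2IMes) (5 mol%), 2-methylbut-2-ene/CH2Cl2, 40 °C; then LiOH, THF/H2O, 0 °C; aq. HCl work-up
Reagents that add atoms: 2-methylbut-2-ene (CC=C(C)C); lithium hydroxide ([Li+].[OH-])
Why: Olefin cross-metathesis turns the disubstituted butenyl alkene into the prenyl group (the trisubstituted, 1,1-disubstituted and dienone alkenes react much more slowly), then mild saponification opens the enol lactone to the acid and the enolised triketone without touching a stereocentre.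

**Compound list**

1 | ethyl (3S)-3-hydroxybutanoate | C[C@H](O)CC(=O)OCC | starting material
2 | ethyl (2S,3S)-3-hydroxy-2-methylbutanoate | C[C@H](O)[C@H](C)C(=O)OCC | intermediate
3 | (2S,3S)-3-hydroxy-2-methylbutanoic acid | C[C@H](O)[C@H](C)C(=O)O | intermediate
4 | phloroglucinol (benzene-1,3,5-triol) | Oc1cc(O)cc(O)c1 | starting material
5 | 3,5-dihydroxyphenyl (2S,3S)-3-hydroxy-2-methylbutanoate | C[C@H](O)[C@H](C)C(=O)Oc1cc(O)cc(O)c1 | intermediate
6 | (2S,3S)-3-hydroxy-2-methyl-1-(2,4,6-trihydroxyphenyl)butan-1-one | C[C@H](O)[C@H](C)C(=O)c1c(O)cc(O)cc1O | intermediate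
7 | (2R,3S)-5,7-dihydroxy-2,3-dimethylchroman-4-one | O=C1[C@@H](C)[C@@H](C)Oc2cc(O)cc(O)c12 | intermediate
8 | (2R,3S)-5-hydroxy-2,3-dimethyl-7-[tri(propan-2-yl)silyloxy]chroman-4-one | O=C1[C@@H](C)[C@@H](C)Oc2cc(O[Si](C(C)C)(C(C)C)C(C)C)cc(O)c12 | intermediate
9 | (2R,3S)-5-hydroxy-6-iodo-2,3-dimethyl-7-[tri(propan-2-yl)silyloxy]chroman-4-one | O=C1[C@@H](C)[C@@H](C)Oc2cc(O[Si](C(C)C)(C(C)C)C(C)C)c(I)c(O)c12 | intermediate
10 | (2R,3S)-5,7-dihydroxy-6-iodo-2,3-dimethylchroman-4-one | O=C1[C@@H](C)[C@@H](C)Oc2cc(O)c(I)c(O)c12 | intermediate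
11 | (3R)-3-hydroxy-3-phenylpropanoic acid | OC(=O)C[C@@H](O)c1ccccc1 | starting material
12 | (4R)-4-phenyloxetan-2-one | O=C1C[C@H](c2ccccc2)O1 | intermediate
13 | (3S)-3-[(2R,3S)-5,7-dihydroxy-6-iodo-2,3-dimethyl-4-oxochroman-8-yl]-3-phenylpropanoic acid | O=C1[C@@H](C)[C@@H](C)Oc2c([C@@H](CC(=O)O)c3ccccc3)c(O)c(I)c(O)c12 | intermediate
14 | (2R,3S,10S)-5-hydroxy-6-iodo-2,3-dimethyl-10-phenyl-2,3,9,10-tetrahydropyrano[2,3-f]chromene-4,8-dione (lactone of 13 onto O7) | O=C1[C@@H](C)[C@@H](C)Oc2c3[C@H](c4ccccc4)CC(=O)Oc3c(I)c(O)c12 | intermediate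
15 | methyl (2R)-oxirane-2-carboxylate | COC(=O)[C@H]1CO1 | starting material
16 | methyl (2R)-2-hydroxy-5-methylhex-5-enoate | COC(=O)[C@H](O)CCC(C)=C | intermediate
17 | methyl (2R)-5-methyl-2-(trifluoromethylsulfonyloxy)hex-5-enoate | COC(=O)[C@H](OS(=O)(=O)C(F)(F)F)CCC(C)=C | intermediate
18 | methyl (2R)-5-methyl-2-(2-methylprop-1-en-1-yl)hex-5-enoate | COC(=O)[C@@H](C=C(C)C)CCC(C)=C | intermediate
19 | (2R)-5-methyl-2-(2-methylprop-1-en-1-yl)hex-5-en-1-ol | OC[C@@H](C=C(C)C)CCC(C)=C | intermediate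
20 | (2R)-1-iodo-5-methyl-2-(2-methylprop-1-en-1-yl)hex-5-ene | IC[C@@H](C=C(C)C)CCC(C)=C | intermediate
21 | [(2R)-5-methyl-2-(2-methylprop-1-en-1-yl)hex-5-en-1-yl]zinc iodide | I[Zn]C[C@@H](C=C(C)C)CCC(C)=C | intermediate
22 | (2R,3S,10S)-5-hydroxy-2,3-dimethyl-6-[(2S)-5-methyl-2-(2-methylprop-1-en-1-yl)hex-5-en-1-yl]-10-phenyl-2,3,9,10-tetrahydropyrano[2,3-f]chromene-4,8-dione | O=C1[C@@H](C)[C@@H](C)Oc2c3[C@H](c4ccccc4)CC(=O)Oc3c(C[C@@H](C=C(C)C)CCC(C)=C)c(O)c12 | intermediate
23 | (2S)-but-3-en-2-ol | C[C@H](O)C=C | starting material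
24 | 5-O-[(2R)-but-3-en-2-yl] ether of 22 | O=C1[C@@H](C)[C@@H](C)Oc2c3[C@H](c4ccccc4)CC(=O)Oc3c(C[C@@H](C=C(C)C)CCC(C)=C)c(O[C@H](C)C=C)c12 | intermediate
25 | (2R,3S,6R,10S)-6-[(2E)-but-2-en-1-yl]-2,3-dimethyl-6-[(2S)-5-methyl-2-(2-methylprop-1-en-1-yl)hex-5-en-1-yl]-10-phenyl-2,3,9,10-tetrahydropyrano[2,3-f]chromene-4,5,8(6H)-trione | C=C(C)CC[C@H](C=C(C)C)C[C@@]1(C/C=C/C)C(=O)C2=C(O[C@H](C)[C@H](C)C2=O)C3=C1OC(=O)C[C@H]3c4ccccc4 | intermediate
26 | (2R,3S,6S,10S)-2,3-dimethyl-6-(3-methylbut-2-en-1-yl)-6-[(2S)-5-methyl-2-(2-methylprop-1-en-1-yl)hex-5-en-1-yl]-10-phenyl-2,3,9,10-tetrahydropyrano[2,3-f]chromene-4,5,8(6H)-trione | C=C(C)CC[C@H](C=C(C)C)C[C@@]1(CC=C(C)C)C(=O)C2=C(O[C@H](C)[C@H](C)C2=O)C3=C1OC(=O)C[C@H]3c4ccccc4 | intermediate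
27 | (3S)-3-{(2R,3S,6S)-4-hydroxy-2,3-dimethyl-6-(3-methylbut-2-en-1-yl)-6-[(2S)-5-methyl-2-(2-methylprop-1-en-1-yl)hex-5-en-1-yl]-5,7-dioxo-3,5,6,7-tetrahydro-2H-chromen-8-yl}-3-phenylpropanoic acid (CNP0155375.1) | C=C(C)CC[C@H](C=C(C)C)C[C@@]1(CC=C(C)C)C(=O)C2=C(O)[C@@H](C)[C@@H](C)OC2=C([C@@H](CC(=O)O)c2ccccc2)C1=O | target

**Step count and risk**

Total: 15 steps. Longest linear sequence: 10 steps (steps 1–6, 8, 13, 14, 15). The side chain (steps 9–12) and the lactone (step 7) are made separately.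

The three steps most likely to fail:

Step 8 (the proposed lactone opening). Ionisation to a free benzylic cation would erode the enantiomeric purity or give styrene by loss of CO2. The fallback uses known chemistry and sets out from 10. Lewis-acid (BF3·OEt2) Friedel–Crafts opening of commercial methyl (2R,3S)-3-phenylglycidate (COC(=O)[C@@H]1O[C@H]1c1ccccc1) at its benzylic carbon with inversion, with lactonisation onto O7, gives the 9-hydroxy lactone F1. Acetylation (Ac2O, pyridine) gives the acetate F2, and SmI2 in THF/MeOH at −78 °C removes the α-acyloxy group. The route is rejoined at 14.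

Step 14 (Mitsunobu etherification of a hindered, chelated phenol and the Claisen shift). The ether may form poorly, or ionisation may erode the chirality transfer. The fallback sets out from 22. Aqueous KOH at 0 °C opens the lactone to the ring-opened hydroxy acid F3 (as its trianion), which is C-alkylated at C6 with 1-bromo-3-methylbut-2-ene, the classical dearomative prenylation of acylphloroglucinols. This gives 27 directly together with its C6 epimer F4, which is removed by preparative HPLC. The route is rejoined at 27; this path gives no control at the quaternary carbon.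

Step 6 (regioselective iodination). Iodination at C8 instead of C6 would misplace both later substituents. The fallback sets out from 7 (with 12) and settles the regiochemistry by separation instead. The alkylation and lactonisation of step 8 (or the glycidate sequence above) is run on 7 itself, giving the angular lactone F5 and the linear isomer F6. After chromatography, F5 is iodinated at its single free ring carbon with N-iodosuccinimide in MeCN. The route is rejoined at 14.

Further compounds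
F1 | step 8 | (2R,3S,9R,10S)-5,9-dihydroxy-6-iodo-2,3-dimethyl-10-phenyl-2,3,9,10-tetrahydropyrano[2,3-f]chromene-4,8-dione | O=C1[C@@H](C)[C@@H](C)Oc2c3[C@H](c4ccccc4)[C@@H](O)C(=O)Oc3c(I)c(O)c12
F2 | step 8 | (2R,3S,9R,10S)-5-hydroxy-6-iodo-2,3-dimethyl-4,8-dioxo-10-phenyl-2,3,9,10-tetrahydropyrano[2,3-f]chromen-9-yl acetate | O=C1[C@@H](C)[C@@H](C)Oc2c3[C@H](c4ccccc4)[C@@H](OC(C)=O)C(=O)Oc3c(I)c(O)c12
F3 | step 14 | (3S)-3-[(2R,3S)-5,7-dihydroxy-2,3-dimethyl-6-[(2S)-5-methyl-2-(2-methylprop-1-en-1-yl)hex-5-en-1-yl]-4-oxochroman-8-yl]-3-phenylpropanoic acid | O=C1[C@@H](C)[C@@H](C)Oc2c([C@@H](CC(=O)O)c3ccccc3)c(O)c(C[C@@H](C=C(C)C)CCC(C)=C)c(O)c12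
F4 | step 14 | C6 epimer of 27 (6R) | C=C(C)CC[C@H](C=C(C)C)C[C@]1(CC=C(C)C)C(=O)C2=C(O)[C@@H](C)[C@@H](C)OC2=C([C@@H](CC(=O)O)c2ccccc2)C1=O
F5 | step 6 | (2R,3S,10S)-5-hydroxy-2,3-dimethyl-10-phenyl-2,3,9,10-tetrahydropyrano[2,3-f]chromene-4,8-dione | O=C1[C@@H](C)[C@@H](C)Oc2c3[C@H](c4ccccc4)CC(=O)Oc3cc(O)c12
F6 | step 6 | (2R,3S,6S)-5-hydroxy-2,3-dimethyl-6-phenyl-2,3,6,7-tetrahydropyrano[3,2-g]chromene-4,8-dione | O=C1[C@@H](C)[C@@H](C)Oc2cc3OC(=O)C[C@@H](c4ccccc4)c3c(O)c12
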